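Ring B (C5–C10) is taken out of a seven-membered ring. Because ring A is a lactone, the quaternary C10 carries C1 outside ring B, and C1 is oxygenated; ring B with a C1 aldehyde is therefore the semipinacol product of a cycloheptene oxide in which C1 sits between C10 and C5. The precursor is a trans-fused bicyclo[5.4.0]undecenone α-epoxide made from (S)-carvone (ring C, C9, C10) by two alkylations and a ring-closing metathesis. In one operation the Lewis acid moves C5 from C1 to C10: the ring contracts to ring B, C10 is set stereospecifically and C1 appears as the aldehyde from which ring A is grown; rings D and E are built on C14.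

Key step: step 10

Remark: atoms carry the breviane numbering of this skeleton – ring A lactone C1(OAc)–C2–C3(=O)–O–C4(Me)2–C5–C10, ring B C5–C6–C7–C8–C9–C10, ring C C8–C9–C11–C12=C13–C14, lactone ring D C14–C15–C16–C17(=O)–O, furanone ring E spiro at C16; α/β refer to the usual drawing (8-Me and 10-Me β); the allylborane of step 18 and the zinc reagent of step 13 are assumed to be bought as solutions.

Step 1
Reactants: 1 penta-1,4-diene
Product: 2 3-vinylpent-4-en-1-ol
Conditions: n-BuLi, THF, −78 to 0 °C; ethylene oxide, −78 °C to rt
Reagents that add atoms: ethylene oxide C1CO1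
Why: The pentadienyl anion opens the epoxide mainly through its central carbon (the kinetic site, as in protonation and alkylation of pentadienyl anions), which gives the skipped diene with two equivalent vinyl groups.

Step 2
Reactants: 2 3-vinylpent-4-en-1-ol
Product: 3 3-(2-iodoethyl)penta-1,4-diene
Conditions: I2, PPh3, imidazole, CH2Cl2, 0 °C
Reagents that add atoms: iodine II
Why: Appel-type iodination of the primary alcohol proceeds by SN2 displacement of the alkoxyphosphonium ion and leaves the 1,4-diene untouched.

Step 3
Reactants: 4 methyl 2-methyl-3-oxobutanoate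
Product: 5 methyl (E)-3-methoxy-2-methylbut-2-enoate
Conditions: HC(OMe)3, H2SO4 (cat.), MeOH, rt
Reagents that add atoms: trimethyl orthoformate COC(OC)OC
Why: Acid-catalysed ketalisation of the ketone and loss of methanol give the conjugated enol ether, whose double-bond geometry is of no consequence later.

Step 4
Reactants: 5 methyl (E)-3-methoxy-2-methylbut-2-enoate
Product: 6 (E)-3-methoxy-2-methylbut-2-enoic acid
Conditions: NaOH, MeOH/H2O, 60 °C; cold 1 M HCl to pH 3
Reagents that add atoms: sodium hydroxide [Na+].[OH-]
Why: Saponification cleaves the ester, and brief cold acidification preserves the acid-labile enol ether.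

Step 5
Reactants: 6 (E)-3-methoxy-2-methylbut-2-enoic acid
Product: 7 (E)-3-methoxy-2-methylbut-2-enoyl chloride
Conditions: (COCl)2, DMF (cat.), CH2Cl2, 0 °C to rt; used crude
Reagents that add atoms: oxalyl chloride ClC(=O)C(=O)Cl
Why: Chloroiminium-catalysed acid chloride formation is anhydrous and keeps the enol ether.

Step 6
Reactants: 8 (S)-(+)-carvone
Product: 9 6-methylcarvone (C6 epimers)
Conditions: LiN(i-Pr)2 (LDA), THF, −78 °C; MeI
Reagents that add atoms: iodomethane CI
Why: The kinetic α′-enolate is methylated at C6 (enolate alkylation); the new centre is planarised again in step 7, so its configuration does not matter.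

Step 7
Reactants: 9 6-methylcarvone (C6 epimers); 3 3-(2-iodoethyl)penta-1,4-diene
Product: 10 (5R,6R)-6-methyl-6-(3-vinylpent-4-enyl)carvone
Conditions: LDA, THF, −78 to 0 °C; HMPA, then 3, −78 °C to rt
Reagents that add atoms: none
Why: SN2 alkylation of the tetrasubstituted lithium enolate takes place on the face anti to the C9 isopropenyl group, which sets the quaternary C8 with the methyl cis to isopropenyl (8β-methyl, chain α).

Step 8
Reactants: 10 (5R,6R)-6-methyl-6-(3-vinylpent-4-enyl)carvone
Product: 11 cycloheptene-fused enone (C1=C10, 5β-vinyl, 8β-methyl, 9α-H)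
Conditions: second-generation Grubbs catalyst (H2IMes)(PCy3)Cl2Ru=CHPh (cat.), CH2Cl2 (dilute), 40 °C
Reagents that add atoms: none
Why: Ring-closing metathesis joins the isopropenyl group to one of the two diastereotopic vinyl groups and closes the trans-fused cycloheptene; the vinyl group that stays behind should take the pseudo-equatorial (β) site of the chair cycloheptene, which corresponds to 5α-H and is also the thermodynamic configuration once C5 is α to the C4 ketone.

Step 9
Reactants: 11 cycloheptene-fused enone
Product: 12 1α,10α-epoxide of 11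
Conditions: mCPBA, NaHCO3, CH2Cl2, 0 °C
Reagents that add atoms: 3-chloroperoxybenzoic acid OOC(=O)c1cccc(Cl)c1
Why: Prilezhaev epoxidation selects the electron-rich trisubstituted C1=C10 bond over the vinyl group and the enone alkene, and the peracid should approach the α face because the axial 8β-methyl group covers the β face.

Step 10
Reactants: 12 1α,10α-epoxide
Product: 13 ring B aldehyde (10β-methyl, 10-formyl, 5β-vinyl, 5α-H)
Conditions: MeAl(OAr)2 (MABR; Ar = 4-bromo-2,6-di-tert-butylphenyl), CH2Cl2, −78 to −40 °C
Reagents that add atoms: none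
Why: The bulky Lewis acid binds the epoxide oxygen, the C10–O bond at the tertiary carbon ionises and, in the same event, the C1–C5 bond migrates to C10 on the face opposite the leaving oxygen while C1–O becomes the aldehyde carbonyl (semipinacol, Meinwald-type rearrangement). The closest known reaction type is the MABR-promoted rearrangement of trisubstituted epoxides to α-quaternary aldehydes by alkyl shift, including ring contraction of 1-methylcycloalkene oxides. No ring is closed by joining chain ends: ring B (C5–C6–C7–C8–C9–C10) arises because the seven-membered ring loses C1 to the exocyclic position on C10, a contraction by one atom through a 1,2-shift. C10 is the only new stereocentre and is fixed by the epoxide, since C5 enters anti to the α-oxygen so that the methyl stays β and C1 takes the equatorial site, while C5 migrates with retention and keeps its α-hydrogen. The step needs alkyl rather than hydride shift from C1 and a concerted, stereospecific course; these are secured by the aluminium reagent (which favours alkyl shift and shields the aldehyde formed), the good migratory aptitude of the allylic secondary C5, the relief of seven-ring strain and the low temperature, with the enone and the vinyl group inert.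

Step 11
Reactants: 13 ring B aldehyde
Product: 14 1,3-dioxolane of 13
Conditions: TMSOCH2CH2OTMS, TMSOTf (cat.), CH2Cl2, −78 °C
Reagents that add atoms: 1,2-bis(trimethylsilyloxy)ethane C[Si](C)(C)OCCO[Si](C)(C)C
Why: Silyl-triflate-catalysed acetalisation is selective for the aldehyde over the hindered enone at low temperature and masks C1 against the enolate chemistry that follows.

Step 12
Reactants: 14 1,3-dioxolane
Product: 15 dienyl triflate (C11=C12, C13=C14–OTf)
Conditions: KN(SiMe3)2, PhNTf2, THF, −78 °C
Reagents that add atoms: N-phenylbis(trifluoromethanesulfonimide) O=S(=O)(N(c1ccccc1)S(=O)(=O)C(F)(F)F)C(F)(F)F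
Why: With C8 quaternary the only acidic position is the γ-carbon C11, so the extended dienolate forms and is sulfonylated on oxygen to give the linear dienyl triflate (enol triflate formation).

Step 13
Reactants: 15 dienyl triflate
Product: 16 ethyl 3-(dienyl)propanoate (C14–C15H2–C16H2–C17O2Et)
Conditions: BrZnCH2CH2CO2Et, Pd(PPh3)4 (cat.), LiCl, THF, 50 °C
Reagents that add atoms: (3-ethoxy-3-oxopropyl)zinc bromide CCOC(=O)CC[Zn]Br
Why: Negishi coupling of the alkenyl triflate with the ester-stabilised alkylzinc reagent forms the C14–C15 bond and leaves the isolated alkenes and the acetal untouched.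

Step 14
Reactants: 16 ethyl 3-(dienyl)propanoate
Product: 18 spirolactone (ring D, lactone O α on C14, C12=C13), via dienyl acid 17 (not isolated)
Conditions: LiOH, THF/H2O, rt; 1 M HCl to pH 3, extraction; camphorsulfonic acid (cat.), CH2Cl2, 0 °C to rt
Reagents that add atoms: lithium hydroxide [Li+].[OH-]
Why: Saponification frees the acid, and acid-catalysed hydroacyloxylation of the 1,3-diene (protonation at the less hindered terminus C11, capture of the allyl cation at its tertiary end C14 in a five-membered ring) gives the spirolactone with C12=C13 in place, the carboxyl oxygen adding axially from the α face anti to the 8β-methyl group, which sets C14.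

Step 15
Reactants: 18 spirolactone; 7 (E)-3-methoxy-2-methylbut-2-enoyl chloride
Product: 19 16-acyl spirolactone (C16 enolisable)
Conditions: LDA (2.2 equiv), THF, −78 °C; then 7
Reagents that add atoms: none
Why: Claisen-type C-acylation of the lithium lactone enolate (the second equivalent of base takes up the acidic β-keto lactone proton) installs all carbons of ring E.

Step 16
Reactants: 19 16-acyl spirolactone
Product: 22 spirofuranone aldehyde (rings D and E complete, C1 formyl), via hydroxy ketolactone 20 (not isolated), via furanone acetal 21 (not isolated)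
Conditions: KN(SiMe3)2, THF, −78 °C; 2-(phenylsulfonyl)-3-phenyloxaziridine; then TsOH·H2O, acetone/H2O, rt
Reagents that add atoms: 2-(phenylsulfonyl)-3-phenyloxaziridine O=S(=O)(N1OC1c1ccccc1)c1ccccc1; water O
Why: The enolate of the β-keto lactone is hydroxylated by the N-sulfonyloxaziridine on the lactone face turned away from the quaternary C8 (towards the flat C13), which sets C16 with the oxygen syn to C13, and acid then lets the tertiary hydroxyl add to the β-methoxy enone with loss of methanol (furan-3(2H)-one formation from an α′-hydroxy 1,3-dicarbonyl equivalent) while the dioxolane is hydrolysed.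

Step 17
Reactants: 22 spirofuranone aldehyde
Product: 23 5-acetyl aldehyde
Conditions: PdCl2 (cat.), CuCl, O2, DMF/H2O, rt
Reagents that add atoms: water O
Why: Wacker oxidation converts the monosubstituted alkene into the methyl ketone with Markovnikov regiochemistry, the trisubstituted and furanone alkenes being unreactive, and C5 stays in its equatorial configuration.

Step 18
Reactants: 23 5-acetyl aldehyde
Product: 24 (1S)-homoallylic alcohol
Conditions: B-allyldiisopinocampheylborane from (+)-α-pinene, Et2O, −78 °C; then ethanolamine, rt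
Reagents that add atoms: B-allyldiisopinocampheylborane C=CCB([C@@H]1C[C@@H]2C[C@H]([C@H]1C)C2(C)C)[C@@H]1C[C@@H]2C[C@H]([C@H]1C)C2(C)C
Why: Reagent-controlled asymmetric allylboration through a chair transition state delivers the allyl group to the Si face of the neopentyl-type aldehyde (1S, hydroxyl α) and does not touch the ketones or the lactone.

Step 19
Reactants: 24 (1S)-homoallylic alcohol
Product: 25 diol (C1–OH, C4–OH)
Conditions: MeMgBr (excess), THF, −78 to −40 °C; aq. NH4Cl
Reagents that add atoms: methylmagnesium bromide C[Mg]Br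
Why: The Grignard reagent (one equivalent is spent on the hydroxyl) adds to the methyl ketone, the only unhindered carbonyl, since the lactone and the vinylogous ester carbonyls are flanked by the spiro quaternary C16 and are less electrophilic at low temperature.

Step 20
Reactants: 25 diol
Product: 26 C1 acetate
Conditions: Ac2O, pyridine, DMAP (cat.), CH2Cl2, 0 °C to rt
Reagents that add atoms: acetic anhydride CC(=O)OC(C)=O
Why: Acylation is confined to the secondary C1 hydroxyl because the tertiary C4 hydroxyl is not acetylated under these conditions.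

Step 21
Reactants: 26 C1 acetate
Product: 28 seven-membered lactol (C3 anomers), via hydroxy aldehyde 27 (not isolated)
Conditions: OsO4 (cat.), NaIO4, 2,6-lutidine, dioxane/H2O, 0 °C to rt
Reagents that add atoms: osmium tetroxide O=[Os](=O)(=O)=O; sodium periodate [Na+].[O-]I(=O)(=O)=O
Why: Lemieux–Johnson cleavage selects the unhindered monosubstituted alkene over the hindered C12=C13 bond and the electron-poor furanone alkene, and the C3 aldehyde is trapped by the C4 hydroxyl as the lactol.

Step 22
Reactants: 28 seven-membered lactol
Product: 29 CNP0131208.2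
Conditions: TEMPO (cat.), PhI(OAc)2, CH2Cl2, rt
Reagents that add atoms: none
Why: Oxoammonium-mediated oxidation of the lactol gives the ε-lactone and so closes ring A without acylating a tertiary alcohol, and the β-acetoxy group survives the non-basic conditions.

Compound list
1 | penta-1,4-diene | C=CCC=C | starting material
2 | 3-vinylpent-4-en-1-ol | OCCC(C=C)C=C | intermediate
3 | 3-(2-iodoethyl)penta-1,4-diene | ICCC(C=C)C=C | intermediate
4 | methyl 2-methyl-3-oxobutanoate | COC(=O)C(C)C(C)=O | starting material
5 | methyl (E)-3-methoxy-2-methylbut-2-enoate | COC(=O)/C(C)=C(/OC)C | intermediate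
6 | (E)-3-methoxy-2-methylbut-2-enoic acid | OC(=O)/C(C)=C(/OC)C | intermediate
7 | (E)-3-methoxy-2-methylbut-2-enoyl chloride | ClC(=O)/C(C)=C(/OC)C | intermediate
8 | (S)-(+)-carvone | CC1=CC[C@@H](CC1=O)C(C)=C | starting material
9 | (5S)-2,6-dimethyl-5-(prop-1-en-2-yl)cyclohex-2-en-1-one, C6 epimers | CC1[C@H](CC=C(C)C1=O)C(C)=C | intermediate
10 | (5R,6R)-2,6-dimethyl-5-(prop-1-en-2-yl)-6-(3-vinylpent-4-en-1-yl)cyclohex-2-en-1-one (6-methyl cis to isopropenyl) | C=CC(C=C)CC[C@]1(C)[C@H](CC=C(C)C1=O)C(C)=C | intermediate
11 | trans-fused bicyclo[5.4.0]undecadienone: carvone enone ring fused at C8–C9 to the cycloheptene C9–C10(Me)=C1H–C5H(vinyl)–C6H2–C7H2–C8(Me); 5β-vinyl, 8β-methyl, 9α-H | C=C[C@@H]1CC[C@]2(C)[C@H](CC=C(C)C2=O)C(C)=C1 | intermediate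
12 | 1α,10α-epoxide of 11 | C=C[C@@H]1CC[C@]2(C)[C@H](CC=C(C)C2=O)[C@@]3(C)O[C@@H]13 | intermediate
13 | ring B aldehyde: rings B and C, C10 with β-methyl and formyl (C1), C5 with β-vinyl (5α-H), ring C enone | C=C[C@@H]1CC[C@]2(C)[C@H](CC=C(C)C2=O)[C@@]1(C)C=O | intermediate
14 | 1,3-dioxolane of 13 | C=C[C@@H]1CC[C@]2(C)[C@H](CC=C(C)C2=O)[C@@]1(C)C1OCCO1 | intermediate
15 | dienyl triflate (C11=C12–C13(Me)=C14–OTf) | C=C[C@@H]1CC[C@]2(C)[C@H](C=CC(C)=C2OS(=O)(=O)C(F)(F)F)[C@@]1(C)C1OCCO1 | intermediate
16 | ethyl ester with the C15–C16–C17 chain on C14 of the diene | C=C[C@@H]1CC[C@]2(C)[C@H](C=CC(C)=C2CCC(=O)OCC)[C@@]1(C)C1OCCO1 | intermediate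
17 | dienyl acid | C=C[C@@H]1CC[C@]2(C)[C@H](C=CC(C)=C2CCC(=O)O)[C@@]1(C)C1OCCO1 | intermediate (not isolated)
18 | spiro-γ-lactone (ring D; 14S, lactone O α; C12=C13) | C=C[C@@H]1CC[C@]2(C)[C@H](CC=C(C)[C@@]23CCC(=O)O3)[C@@]1(C)C1OCCO1 | intermediate
19 | 16-[(E)-3-methoxy-2-methylbut-2-enoyl] spirolactone, C16 epimers/enol | C=C[C@@H]1CC[C@]2(C)[C@H](CC=C(C)[C@@]23CC(C(=O)/C(C)=C(/OC)C)C(=O)O3)[C@@]1(C)C1OCCO1 | intermediate
20 | (16R)-16-hydroxy derivative of 19 | C=C[C@@H]1CC[C@]2(C)[C@H](CC=C(C)[C@@]23C[C@@](O)(C(=O)/C(C)=C(/OC)C)C(=O)O3)[C@@]1(C)C1OCCO1 | intermediate (not isolated)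
21 | spirofuranone spirolactone (rings D and E), C1 as dioxolane | C=C[C@@H]1CC[C@]2(C)[C@H](CC=C(C)[C@@]23C[C@]4(OC(C)=C(C)C4=O)C(=O)O3)[C@@]1(C)C1OCCO1 | intermediate (not isolated)
22 | spirofuranone spirolactone with C1 formyl and 5β-vinyl | C=C[C@@H]1CC[C@]2(C)[C@H](CC=C(C)[C@@]23C[C@]4(OC(C)=C(C)C4=O)C(=O)O3)[C@@]1(C)C=O | intermediate
23 | 5-acetyl (C4 ketone) aldehyde | CC(=O)[C@@H]1CC[C@]2(C)[C@H](CC=C(C)[C@@]23C[C@]4(OC(C)=C(C)C4=O)C(=O)O3)[C@@]1(C)C=O | intermediate
24 | (1S)-homoallylic alcohol (C1–OH α, allyl = C2, C3 and one extra carbon) | CC(=O)[C@@H]1CC[C@]2(C)[C@H](CC=C(C)[C@@]23C[C@]4(OC(C)=C(C)C4=O)C(=O)O3)[C@@]1(C)[C@@H](O)CC=C | intermediate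
25 | diol with C4(OH)Me2 on C5 and C1–OH | CC(C)(O)[C@@H]1CC[C@]2(C)[C@H](CC=C(C)[C@@]23C[C@]4(OC(C)=C(C)C4=O)C(=O)O3)[C@@]1(C)[C@@H](O)CC=C | intermediate
26 | C1 acetate of 25 | CC(C)(O)[C@@H]1CC[C@]2(C)[C@H](CC=C(C)[C@@]23C[C@]4(OC(C)=C(C)C4=O)C(=O)O3)[C@@]1(C)[C@@H](OC(C)=O)CC=C | intermediate
27 | hydroxy aldehyde (C3 aldehyde, C4–OH free) | CC(C)(O)[C@@H]1CC[C@]2(C)[C@H](CC=C(C)[C@@]23C[C@]4(OC(C)=C(C)C4=O)C(=O)O3)[C@@]1(C)[C@@H](OC(C)=O)CC=O | intermediate (not isolated)
28 | seven-membered lactol (ring A at lactol level, C3 anomers) | CC(=O)O[C@H]1CC(O)OC(C)(C)[C@@H]2CC[C@]3(C)[C@H](CC=C(C)[C@@]34C[C@]3(OC(C)=C(C)C3=O)C(=O)O4)[C@@]12C | intermediate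
29 | CNP0131208.2 (1S,5R,8R,9R,10R,14S,16R) | CC(=O)O[C@H]1CC(=O)OC(C)(C)[C@@H]2CC[C@]3(C)[C@H](CC=C(C)[C@@]34C[C@]3(OC(C)=C(C)C3=O)C(=O)O4)[C@@]12C | target

Total step count: 22. Longest linear sequence: 18 steps (steps 1, 2, then 7 to 22, from penta-1,4-diene); 17 steps from (S)-carvone.

Steps most likely to fail

Step 10. After ionisation of the C10–O bond a 1,2-hydride shift from C1 (giving the cycloheptanone) may compete with migration of the C1–C5 bond, a longer-lived C10 cation would erode the anti course, and the Lewis-acid-bound aldehyde could undergo a carbonyl-ene reaction with the C5 vinyl group. The fallback replaces the cationic opening by a halohydrin semipinacol shift in which only the ring bond or the oxygen can be antiperiplanar to the leaving group. It sets out from 11: NBS in aqueous DME gives the bromohydrin F1 (bromonium on the α face, water at C10 from the β face); K2CO3 in MeOH closes it to the 1β,10β-epoxide F2; MgBr2·OEt2 in Et2O/toluene opens F2 at C10 with inversion to the magnesium alkoxide of the bromohydrin F3 (10α-Br, 1β-O), in which the C1 hydrogen is cis to bromine and cannot migrate; on warming, C5 displaces bromide from the β face and the route is rejoined at 13 with the same C10 configuration.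

Step 14. The diene may be protonated at the wrong carbon, the allyl cation may be captured at C12 or from the β face, and the acid may isomerise the diene before the carboxyl group closes. The fallback uses a kinetically controlled, non-acidic halolactonisation. It sets out from the acid 17 (saponification half of step 14): I2 and NaHCO3 in MeCN at 0 °C give the iodo spirolactone F4 (oxygen on C14, allylic iodine at C11; a C13 iodide regioisomer would behave the same way); Bu3SnH with AIBN in benzene at 80 °C then removes the iodine through the allyl radical, which takes up hydrogen at the less hindered C11, and the route is rejoined at 18.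

Step 16. The oxaziridine may approach the C16 enolate from the face syn to C8 or without clear preference (the two faces differ only by the quaternary C8 against the vinylic C13), and the α-hydroxy β-keto lactone may suffer retro-Claisen cleavage under base. The fallback inverts the order of bond formation at C16, so that a carbon nucleophile instead of an oxygen electrophile enters from the more accessible face. It sets out from 18: LDA and the same oxaziridine give the 16-hydroxy lactone F5; Dess–Martin periodinane gives the 16-oxo lactone F6; 1-ethoxyprop-1-enyllithium (from ethyl prop-1-enyl ether and t-BuLi) adds to the C16 ketone at −78 °C to give the carbinol F7; dilute oxalic acid unmasks the hydroxy ethyl ketone F8; N,N-dimethylacetamide dimethyl acetal in toluene at 100 °C forms the enaminone, which closes to the 4,5-dimethylfuranone, and the route is rejoined at 21, which the aqueous acid of step 16 converts into 22.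

Further compounds
F1 | step 10 | bromohydrin of 11 (10β-OH, 1α-Br) | C=C[C@@H]1CC[C@]2(C)[C@H](CC=C(C)C2=O)[C@](C)(O)[C@H]1Br
F2 | step 10 | 1β,10β-epoxide of 11 | C=C[C@@H]1CC[C@]2(C)[C@H](CC=C(C)C2=O)[C@]3(C)O[C@H]13
F3 | step 10 | bromohydrin (10α-Br, 1β-OH), formed as its magnesium alkoxide | C=C[C@@H]1CC[C@]2(C)[C@H](CC=C(C)C2=O)[C@@](C)(Br)[C@@H]1O
F4 | step 14 | 11-iodo spirolactone (C11 epimers) | C=C[C@@H]1CC[C@]2(C)[C@H](C(I)C=C(C)[C@@]23CCC(=O)O3)[C@@]1(C)C1OCCO1
F5 | step 16 | 16-hydroxy spirolactone (C16 epimers) | C=C[C@@H]1CC[C@]2(C)[C@H](CC=C(C)[C@@]23CC(O)C(=O)O3)[C@@]1(C)C1OCCO1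
F6 | step 16 | 16-oxo spirolactone | C=C[C@@H]1CC[C@]2(C)[C@H](CC=C(C)[C@@]23CC(=O)C(=O)O3)[C@@]1(C)C1OCCO1
F7 | step 16 | (16R)-16-(1-ethoxyprop-1-enyl)-16-hydroxy spirolactone | C=C[C@@H]1CC[C@]2(C)[C@H](CC=C(C)[C@@]23C[C@@](O)(C(OCC)=CC)C(=O)O3)[C@@]1(C)C1OCCO1
F8 | step 16 | (16R)-16-hydroxy-16-propanoyl spirolactone | C=C[C@@H]1CC[C@]2(C)[C@H](CC=C(C)[C@@]23C[C@@](O)(C(=O)CC)C(=O)O3)[C@@]1(C)C1OCCO1
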